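**Strategy.** The route rests on opening ring B of the trans-decalin across C5–C10 and C6–C7. The exocyclic C8 methylene is read as a masked ketone, so that C7=C8(OMe)–C9=C10 becomes an electron-rich diene, C5=C6 (as an E-vinyl sulfone) the dienophile and the ring A atoms C1–C4 the tether. One intramolecular Diels–Alder reaction of this acyclic triene closes rings A and B together and sets C5 and C10 under control of the C3/C4 stereodiad, which comes from an iridium-catalysed tert-(hydroxy)prenylation. The tetrasubstituted diene geometry is fixed earlier by syn-carbocupration of methyl but-2-ynoate.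

Key step: step 12

Remarks on the chemistry. Labdane numbering of the target (C1–C20) is used for all intermediates. Assumption for step 2: the coupling is taken to give the diastereomer in which the secondary hydroxyl and the hydroxymethyl group are anti, and the (S)-Tol-BINAP catalyst is taken to give the (R)-carbinol; if the sense of induction is the opposite, the (R)-ligand is used. Two carbon substituents on C4 then exchange roles: the coupling's hydroxymethyl group becomes C5 and its vinyl group becomes C18.

**Step 1**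
Reactants: 1 3-chloropropan-1-ol; 2 methyl but-2-ynoate
Product: 6 methyl (2Z)-2-bromo-6-hydroxy-3-methylhex-2-enoate, via alkoxide Grignard reagent 3 (not isolated), via alkylcopper 4 (not isolated), via alkenylcopper 5 (not isolated)
Conditions: i-PrMgCl (1.0 equiv), THF, −20 °C; Mg turnings, THF, reflux; CuBr·SMe2 (1.0 equiv), −78 °C; 2, −78 °C; NBS, −78 → −40 °C; aq NH4Cl
Reagents that add atoms: N-bromosuccinimide, O=C1CCC(=O)N1Br
Why: Syn-carbocupration of the ynoate should place the C1 chain and copper cis (ester cis to the C20 methyl), and bromination of the alkenyl–copper bond with retention at low temperature should fix the tetrasubstituted C9=C10 geometry before allenoate equilibration.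

**Step 2**
Reactants: 6 methyl (2Z)-2-bromo-6-hydroxy-3-methylhex-2-enoate; 7 2-methyl-2-vinyloxirane (racemic)
Product: 8 methyl (2Z,6R,7R)-2-bromo-6-hydroxy-7-(hydroxymethyl)-3,7-dimethylnona-2,8-dienoate
Conditions: Ir(allyl)[(S)-Tol-BINAP](4-cyano-3-nitrobenzoate-C,O) (5 mol%, preformed from [Ir(cod)Cl]2), K3PO4 (5 mol%), THF, 45 °C
Reagents that add atoms: none
Why: Redox-neutral transfer-hydrogenative tert-(hydroxy)prenylation: the primary alcohol is dehydrogenated to the aldehyde, the vinyl epoxide is ionised to an (E)-σ-allyliridium species, and a closed chair transition state under catalyst control should set C3 (R) and the C4 quaternary centre with the anti relationship.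

**Step 3**
Reactants: 8 diol
Product: 9 methyl (2Z,6R,7S)-2-bromo-7-formyl-6-hydroxy-3,7-dimethylnona-2,8-dienoate
Conditions: TEMPO (10 mol%), PhI(OAc)2 (1.2 equiv), CH2Cl2, rt
Reagents that add atoms: none
Why: Oxoammonium oxidation should select the primary alcohol (future C5) over the hindered secondary C3 hydroxyl; the quaternary α-carbon cannot epimerise.

**Step 4**
Reactants: 9 aldehyde
Product: 10 methyl (2Z,6R,7R,8E)-2-bromo-7-ethenyl-6-hydroxy-3,7-dimethyl-9-(phenylsulfonyl)nona-2,8-dienoate
Conditions: (EtO)2P(O)CH2SO2Ph, LiCl, DBU, MeCN, 0 °C → rt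
Reagents that add atoms: diethyl [(phenylsulfonyl)methyl]phosphonate, CCOP(=O)(CS(=O)(=O)c1ccccc1)OCC
Why: Horner–Wadsworth–Emmons olefination under mild LiCl/amine conditions should give the (E)-vinyl sulfone (C5=C6) without retro-aldol cleavage of the β-hydroxy aldehyde.

**Step 5**
Reactants: 10 vinyl sulfone
Product: 12 methyl (2Z,6R,7S,8E)-2-bromo-6-hydroxy-7-(hydroxymethyl)-3,7-dimethyl-9-(phenylsulfonyl)nona-2,8-dienoate, via aldehyde 11 (not isolated)
Conditions: O3, CH2Cl2/MeOH, −78 °C (Sudan Red 7B end point); NaBH4, −78 → 0 °C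
Reagents that add atoms: ozone, [O-][O+]=O
Why: Ozonolysis should cleave only the electron-rich vinyl group on C4, the vinyl sulfone and the bromo enoate being deactivated, and cold borohydride reduction should turn the aldehyde into the C18 hydroxymethyl group.

**Step 6**
Reactants: 12 primary alcohol
Product: 13 C18 tert-butyldiphenylsilyl ether of 12 (bromo enoate, free C3 hydroxyl, E-vinyl sulfone retained)
Conditions: TBDPSCl, imidazole, DMF, 0 °C → rt
Reagents that add atoms: tert-butyl(chloro)diphenylsilane, CC(C)(C)[Si](Cl)(c1ccccc1)c1ccccc1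
Why: Silylation should occur at the primary alcohol and leave the secondary C3 hydroxyl, flanked by the quaternary carbon, free.

**Step 7**
Reactants: 14 vinylmagnesium bromide; 15 dimethyl but-2-ynedioate
Product: 18 dimethyl (2Z)-2-ethenylbut-2-enedioate, via vinylcopper 16 (not isolated), via alkenylcopper 17 (not isolated)
Conditions: CuBr·SMe2 (1.0 equiv), THF, −78 °C; 15, −78 °C; aq NH4Cl at −78 °C
Reagents that add atoms: none
Why: Syn-carbocupration of the alkyne and cold protonation should give the maleate geometry, which becomes the Z arrangement of C15 and C16.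

**Step 8**
Reactants: 18 diester
Product: 19 (2Z)-2-ethenylbut-2-ene-1,4-diol
Conditions: i-Bu2AlH (4.5 equiv), CH2Cl2, −78 → 0 °C; aq potassium sodium tartrate (KNaC4H4O6)
Reagents that add atoms: none
Why: 1,2-Reduction of both esters should keep the alkene geometry.

**Step 9**
Reactants: 19 diol
Product: 20 (Z)-1,4-bis(tert-butyldiphenylsilyloxy)-2-ethenylbut-2-ene
Conditions: TBDPSCl (2.2 equiv), imidazole, DMF, rt
Reagents that add atoms: tert-butyl(chloro)diphenylsilane, CC(C)(C)[Si](Cl)(c1ccccc1)c1ccccc1
Why: Standard silylation of two primary allylic alcohols.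

**Step 10**
Reactants: 20 side-chain diene; 13 alkenyl bromide
Product: 22 tetrasubstituted enoate carrying the complete C11–C16 chain on C9 (C8 methyl ester cis to the C20 methyl; free C3 hydroxyl; C18 silyl ether; E-vinyl sulfone C5=C6), via alkylborane 21 (not isolated)
Conditions: 9-BBN dimer, THF, rt; then 13, Pd(dppf)Cl2 (5 mol%), AsPh3, Cs2CO3, DMF/H2O, rt → 45 °C
Reagents that add atoms: none
Why: 9-BBN should add anti-Markovnikov to the terminal vinyl group only, the trisubstituted alkene being shielded by two silyloxymethyl groups, and the B-alkyl Suzuki–Miyaura coupling should form C9–C11 with retention of the alkene geometry.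

**Step 11**
Reactants: 22 enoate
Product: 23 2-methoxydiene triene (C7H2=C8(OMe)–C9=C10 with the tether C1 trans to C8; E-vinyl sulfone C5=C6)
Conditions: Tebbe reagent Cp2Ti(μ-CH2)(μ-Cl)AlMe2 (3 equiv), pyridine, THF/toluene, −40 °C → rt; aq NaOH; filtration through basic Al2O3
Reagents that add atoms: Tebbe reagent Cp2Ti(μ-CH2)(μ-Cl)AlMe2, C[Al-]1(C)C[Ti]([Cl+]1)(C2C=CC=C2)C3C=CC=C3
Why: Carbonyl methylenation of the twisted, hindered ester by the titanocene methylidene released from the Tebbe reagent should give the 2-methoxy-1,3-diene and bring in C7, while the sulfone and silyl ethers are inert and the free hydroxyl only consumes reagent.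

**Step 12**
Reactants: 23 triene
Product: 24 trans-fused bicyclic methyl enol ether (C8(OMe)=C9) with an equatorial 6-phenylsulfonyl group, C20 methyl axial and H5 trans to it
Conditions: toluene (0.005 M), BHT, Et3N (trace), 125 °C, sealed tube
Reagents that add atoms: none
Why: Thermal intramolecular Diels–Alder reaction of a 1,7,9-decatriene, a concerted asynchronous [4+2] cycloaddition between the 2-methoxydiene C7=C8–C9=C10 and the (E)-vinyl sulfone C5=C6; the closest known class is the cycloaddition of (E)-1-sulfonyl-1,7,9-decatrienes and of 2-alkoxy- or 2-silyloxydienes with a fully substituted terminus. Ring A is closed through the new C5–C10 bond with the four-atom tether C1–C4 in a chair (fused mode, the only one this tether allows), and ring B is the cyclohexene made by the cycloaddition itself through C5–C10 and C6–C7. C10 and C5 are set together: the tether is E on the diene, so the diene arm takes the equatorial and the smaller C20 methyl the axial position of the forming chair next to the axial C4 methyl, which should give the trans ring fusion. The π-face is chosen by the C3/C4 stereodiad, since only one chair keeps both the C3 hydroxyl and the C4 silyloxymethyl group equatorial; C6 follows from the E geometry of the sulfone and is erased in step 13. The step needs rate more than regiocontrol: the sulfone lowers the dienophile LUMO and the methoxy group raises the diene HOMO so that cycloaddition should outrun the [1,5]-hydrogen shift open to the (Z)-methyl diene, and the dilute, base-buffered, radical-inhibited medium protects the enol ethers.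

**Step 13**
Reactants: 24 sulfone
Product: 25 desulfonylated bicyclic methyl enol ether
Conditions: Na(Hg) (6% Na), Na2HPO4, MeOH/THF, −20 → 0 °C
Reagents that add atoms: none
Why: Reductive desulfonylation should give C6H2; it is done before the ketone is unmasked, because a β-sulfonyl ketone would eliminate sulfinate.

**Step 14**
Reactants: 25 enol ether
Product: 27 8-oxo decalin with the C9 side chain equatorial (configuration as in the target), via 9-epi ketone 26 (not isolated)
Conditions: 1 M aq HCl, THF, rt; then K2CO3, MeOH, rt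
Reagents that add atoms: water, O
Why: Enol ether hydrolysis followed by base equilibration through the enolate should converge on the thermodynamically preferred C9 epimer with the equatorial side chain (H9 axial, trans to the C20 methyl).

**Step 15**
Reactants: 27 ketone
Product: 28 8(17)-methylene alcohol (free C3 hydroxyl; C15, C16 and C18 as tert-butyldiphenylsilyl ethers)
Conditions: Ph3PCH3Br, KOtBu, toluene, 0 → 90 °C
Reagents that add atoms: methylidenetriphenylphosphorane (formed from Ph3PCH3Br and KOtBu), C=P(c1ccccc1)(c1ccccc1)c1ccccc1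
Why: Wittig methylenation of the hindered C8 ketone with excess salt-free ylide; any C9 epimerisation under base returns to the desired equatorial isomer.

**Step 16**
Reactants: 28 alcohol; 29 angelic acid
Product: 31 C3 angelate tris(silyl ether), via mixed anhydride 30 (not isolated)
Conditions: 2,4,6-trichlorobenzoyl chloride, Et3N, toluene, rt; then 28, toluene, 80 °C
Reagents that add atoms: none
Why: Yamaguchi-type acylation: the alcohol should attack the unhindered angeloyl carbonyl of the mixed anhydride, and leaving out a nucleophilic amine catalyst should limit Z → E isomerisation; C3–OH is the only free hydroxyl.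

**Step 17**
Reactants: 31 tris(silyl ether)
Product: 32 target, (3R,4S,5S,9R,10S)-15,16,18-trihydroxylabda-8(17),13Z-dien-3-yl angelate
Conditions: HF·pyridine, pyridine, THF, 0 °C → rt
Reagents that add atoms: none
Why: Buffered acidic fluoride should cleave the three primary silyl ethers without 1,3-acyl migration from O3 to O18 and without touching the alkenes.

**Compound list**

1 | 3-chloropropan-1-ol | OCCCCl | starting material
2 | methyl but-2-ynoate | CC#CC(=O)OC | starting material
3 | alkoxide Grignard reagent ClMg(CH2)3OMgCl | Cl[Mg]CCCO[Mg]Cl | intermediate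
4 | 3-(chloromagnesiooxy)propylcopper | [Cu]CCCO[Mg]Cl | intermediate
5 | alkenylcopper from syn-carbocupration (copper cis to the chain, ester cis to methyl) | COC(=O)/C([Cu])=C(\C)CCCO[Mg]Cl | intermediate
6 | methyl (2Z)-2-bromo-6-hydroxy-3-methylhex-2-enoate | COC(=O)/C(Br)=C(\C)CCCO | intermediate
7 | 2-methyl-2-vinyloxirane (racemic) | CC1(C=C)CO1 | starting material
8 | methyl (2Z,6R,7R)-2-bromo-6-hydroxy-7-(hydroxymethyl)-3,7-dimethylnona-2,8-dienoate | COC(=O)/C(Br)=C(\C)CC[C@@H](O)[C@](CO)(C)C=C | intermediate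
9 | methyl (2Z,6R,7S)-2-bromo-7-formyl-6-hydroxy-3,7-dimethylnona-2,8-dienoate | COC(=O)/C(Br)=C(\C)CC[C@@H](O)[C@](C=O)(C)C=C | intermediate
10 | methyl (2Z,6R,7R,8E)-2-bromo-7-ethenyl-6-hydroxy-3,7-dimethyl-9-(phenylsulfonyl)nona-2,8-dienoate | COC(=O)/C(Br)=C(\C)CC[C@@H](O)[C@](/C=C/S(=O)(=O)c1ccccc1)(C)C=C | intermediate
11 | methyl (2Z,6R,7R,8E)-2-bromo-7-formyl-6-hydroxy-3,7-dimethyl-9-(phenylsulfonyl)nona-2,8-dienoate | COC(=O)/C(Br)=C(\C)CC[C@@H](O)[C@](/C=C/S(=O)(=O)c1ccccc1)(C)C=O | intermediate
12 | methyl (2Z,6R,7S,8E)-2-bromo-6-hydroxy-7-(hydroxymethyl)-3,7-dimethyl-9-(phenylsulfonyl)nona-2,8-dienoate | COC(=O)/C(Br)=C(\C)CC[C@@H](O)[C@](/C=C/S(=O)(=O)c1ccccc1)(C)CO | intermediate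
13 | C18 tert-butyldiphenylsilyl ether of 12 | COC(=O)/C(Br)=C(\C)CC[C@@H](O)[C@](/C=C/S(=O)(=O)c1ccccc1)(C)CO[Si](c1ccccc1)(c1ccccc1)C(C)(C)C | intermediate
14 | vinylmagnesium bromide | C=C[Mg]Br | starting material
15 | dimethyl but-2-ynedioate | COC(=O)C#CC(=O)OC | starting material
16 | vinylcopper | C=C[Cu] | intermediate
17 | alkenylcopper adduct (copper cis to vinyl, esters cis) | COC(=O)/C([Cu])=C(/C=C)C(=O)OC | intermediate
18 | dimethyl (2Z)-2-ethenylbut-2-enedioate | COC(=O)/C=C(/C=C)C(=O)OC | intermediate
19 | (2Z)-2-ethenylbut-2-ene-1,4-diol | OC/C=C(/C=C)CO | intermediate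
20 | (Z)-1,4-bis(tert-butyldiphenylsilyloxy)-2-ethenylbut-2-ene | C=C/C(CO[Si](c1ccccc1)(c1ccccc1)C(C)(C)C)=C/CO[Si](c1ccccc1)(c1ccccc1)C(C)(C)C | intermediate
21 | B-alkyl-9-BBN adduct of 20 (boron on C11) | CC(C)(C)[Si](c1ccccc1)(c1ccccc1)OC/C=C(/CCB1C2CCCC1CCC2)CO[Si](c1ccccc1)(c1ccccc1)C(C)(C)C | intermediate
22 | tetrasubstituted enoate (ester cis to C20 methyl, full side chain on C9, C3–OH, C18–OTBDPS, E-vinyl sulfone) | COC(=O)/C(CC/C(CO[Si](c1ccccc1)(c1ccccc1)C(C)(C)C)=C/CO[Si](c1ccccc1)(c1ccccc1)C(C)(C)C)=C(\C)CC[C@@H](O)[C@](/C=C/S(=O)(=O)c1ccccc1)(C)CO[Si](c1ccccc1)(c1ccccc1)C(C)(C)C | intermediate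
23 | 2-methoxydiene triene | COC(=C)/C(CC/C(CO[Si](c1ccccc1)(c1ccccc1)C(C)(C)C)=C/CO[Si](c1ccccc1)(c1ccccc1)C(C)(C)C)=C(\C)CC[C@@H](O)[C@](/C=C/S(=O)(=O)c1ccccc1)(C)CO[Si](c1ccccc1)(c1ccccc1)C(C)(C)C | intermediate
24 | trans-fused cycloadduct, 8-methoxy-8-ene, 6-phenylsulfonyl (equatorial, cis to H5) | COC1=C(CC/C(CO[Si](c3ccccc3)(c3ccccc3)C(C)(C)C)=C/CO[Si](c3ccccc3)(c3ccccc3)C(C)(C)C)[C@]2(C)CC[C@@H](O)[C@](C)(CO[Si](c3ccccc3)(c3ccccc3)C(C)(C)C)[C@H]2[C@H](S(=O)(=O)c2ccccc2)C1 | intermediate
25 | desulfonylated bicyclic methyl enol ether | COC1=C(CC/C(CO[Si](c3ccccc3)(c3ccccc3)C(C)(C)C)=C/CO[Si](c3ccccc3)(c3ccccc3)C(C)(C)C)[C@]2(C)CC[C@@H](O)[C@](C)(CO[Si](c3ccccc3)(c3ccccc3)C(C)(C)C)[C@H]2CC1 | intermediate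
26 | 8-oxo decalin, C9 epimer (side chain axial) | O=C1CC[C@H]2[C@@](C)(CC[C@@H](O)[C@]2(C)CO[Si](c3ccccc3)(c3ccccc3)C(C)(C)C)[C@H]1CC/C(=C/CO[Si](c1ccccc1)(c1ccccc1)C(C)(C)C)CO[Si](c1ccccc1)(c1ccccc1)C(C)(C)C | intermediate
27 | 8-oxo decalin, C9 as in the target (side chain equatorial) | O=C1CC[C@H]2[C@@](C)(CC[C@@H](O)[C@]2(C)CO[Si](c3ccccc3)(c3ccccc3)C(C)(C)C)[C@@H]1CC/C(=C/CO[Si](c1ccccc1)(c1ccccc1)C(C)(C)C)CO[Si](c1ccccc1)(c1ccccc1)C(C)(C)C | intermediate
28 | 8(17)-methylene C3 alcohol, tris(silyl ether) | C=C1CC[C@H]2[C@@](C)(CC[C@@H](O)[C@]2(C)CO[Si](c3ccccc3)(c3ccccc3)C(C)(C)C)[C@@H]1CC/C(=C/CO[Si](c1ccccc1)(c1ccccc1)C(C)(C)C)CO[Si](c1ccccc1)(c1ccccc1)C(C)(C)C | intermediate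
29 | angelic acid, (2Z)-2-methylbut-2-enoic acid | C/C=C(/C)C(=O)O | starting material
30 | angelic 2,4,6-trichlorobenzoic mixed anhydride | C/C=C(/C)C(=O)OC(=O)c1c(Cl)cc(Cl)cc1Cl | intermediate
31 | C3 angelate tris(silyl ether) | C=C1CC[C@H]2[C@@](C)(CC[C@@H](OC(=O)/C(C)=C\C)[C@]2(C)CO[Si](c3ccccc3)(c3ccccc3)C(C)(C)C)[C@@H]1CC/C(=C/CO[Si](c1ccccc1)(c1ccccc1)C(C)(C)C)CO[Si](c1ccccc1)(c1ccccc1)C(C)(C)C | intermediate
32 | (3R,4S,5S,9R,10S)-15,16,18-trihydroxylabda-8(17),13Z-dien-3-yl angelate | C=C1CC[C@H]2[C@@](C)(CC[C@@H](OC(=O)/C(C)=C\C)[C@]2(C)CO)[C@@H]1CC/C(=C/CO)CO | target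

**Totals.** Total step count: 17. Longest linear sequence: 14 steps (steps 1–6 and 10–17); steps 7–9 make the side chain.

**Steps most likely to fail**

Step 12. The cycloaddition may be slow at the fully substituted diene terminus bearing the (Z)-methyl group, since the sulfone polarity is not matched to the methoxy group. The [1,5]-hydrogen shift of the diene, cis-fused closure or thermal loss of the allylic silyl ethers could then compete. The fallback moves the ring formation in front of the fragment union. It sets out from 13: Tebbe methylenation (Cp2Ti(μ-CH2)(μ-Cl)AlMe2, pyridine) should give the bromo methoxydiene F1, a smaller triene without the allylic silyl ethers that can be forced to cyclise at 12 kbar in CH2Cl2. This should give the bicyclic 9-bromo enol ether F2, and B-alkyl Suzuki–Miyaura coupling of F2 with alkylborane 21 (Pd(dppf)Cl2, Cs2CO3) comes back to the route at 24.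

Step 2. The alkenyl bromide may be consumed by oxidative addition to the low-valent iridium species, or the anti diastereoselectivity and enantioselectivity may be eroded. The fallback replaces the iridium coupling by a boron allylation, which is indifferent to the bromide. It sets out from 6: oxidation (TEMPO, PhI(OAc)2) should give methyl (2Z)-2-bromo-3-methyl-6-oxohex-2-enoate F3. The reagent (2E)-2-methyl-4-(4,4,5,5-tetramethyl-1,3,2-dioxaborolan-2-yl)but-2-en-1-ol F4 would be prepared from 7 and B2pin2 by CuCl/NaOtBu-catalysed SN2' borylation. Allylboration of F3 with F4 under a chiral phosphoric acid catalyst, through a closed chair transition state, should give the same anti diol and comes back to the route at 8.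

Step 16. Acylation of the hindered C3 hydroxyl may be slow enough that the angeloyl unit isomerises to the tigloyl (E) isomer, or the acylation may stay incomplete. The fallback builds the Z alkene on the ester instead of transferring it. It sets out from 28: esterification with 2-[bis(2,2,2-trifluoroethoxy)phosphoryl]propanoic acid (DCC, DMAP) should give the phosphonate ester F5. Still–Gennari olefination of F5 with acetaldehyde (KN(SiMe3)2, 18-crown-6, THF, −78 °C) should form the (Z)-2-methylbut-2-enoate and comes back to the route at 31.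

**Further compounds**

F1 | step 12 | bromo methoxydiene from 13 (C8 methylenated, C9–Br retained) | COC(=C)/C(Br)=C(\C)CC[C@@H](O)[C@](/C=C/S(=O)(=O)c1ccccc1)(C)CO[Si](c1ccccc1)(c1ccccc1)C(C)(C)C
F2 | step 12 | trans-fused bicyclic 9-bromo-8-methoxy-8-ene with 6-phenylsulfonyl group | COC1=C(Br)[C@]2(C)CC[C@@H](O)[C@](C)(CO[Si](c3ccccc3)(c3ccccc3)C(C)(C)C)[C@H]2[C@H](S(=O)(=O)c2ccccc2)C1
F3 | step 2 | methyl (2Z)-2-bromo-3-methyl-6-oxohex-2-enoate | COC(=O)/C(Br)=C(\C)CCC=O
F4 | step 2 | (2E)-2-methyl-4-(4,4,5,5-tetramethyl-1,3,2-dioxaborolan-2-yl)but-2-en-1-ol | OC/C(C)=C/CB1OC(C)(C)C(C)(C)O1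
F5 | step 16 | C3 2-[bis(2,2,2-trifluoroethoxy)phosphoryl]propanoate of 28 | C=C1CC[C@H]2[C@@](C)(CC[C@@H](OC(=O)C(C)P(=O)(OCC(F)(F)F)OCC(F)(F)F)[C@]2(C)CO[Si](c3ccccc3)(c3ccccc3)C(C)(C)C)[C@@H]1CC/C(=C/CO[Si](c1ccccc1)(c1ccccc1)C(C)(C)C)CO[Si](c1ccccc1)(c1ccccc1)C(C)(C)C
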